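Remark on the chemistry (assumption): the lactol carbon of 24 is taken to hold its configuration only in neutral, aprotic surroundings, because opening to the B6 aldehyde and B5 acid would racemise it. The last step is therefore neutral, and 24 is to be isolated cold and kept away from acid, base and alcohols.

## Structural features

The target is a tetracyclic depsidone. Benzene rings A and B are joined twice, by a diaryl ether oxygen and by an ester whose carbonyl belongs to ring A, and these two links close the seven-membered dioxepinone ring C. Ring A is an orsellinic acid unit (a1 carboxyl carbon, a2 ether oxygen, a3 free aldehyde, a4 methoxy, a5 hydrogen, a6 methyl). Ring B carries the ether oxygen on B1, the ester oxygen on B2, its only hydrogen on B3, a phenol on B4, and a fused five-membered hydroxy lactone (ring D, a 3-hydroxyphthalide) with the lactone carbonyl on B5 and the lactol carbon on B6. The lactol carbon is the only stereocentre, (S)-configured and without a stereogenic neighbour, so nothing in the molecule can be used to control it. Further fragile groups are the aryl ester of ring C (cleaved by hydroxide, alkoxides and amines), the ring A aldehyde and the B4 phenol. The real difficulty is twofold: a pentasubstituted ring B whose ether junction is flanked by four ortho substituents, and a stereocentre that cannot survive acid or base. The key step uses the fact that B1 and B2 are neighbours and both oxygenated, and that B4, para to B1, carries a hydroxyl. B1, B6, B5, B4 and the B4 oxygen map onto a furan bound through C2 to the ether oxygen; B2–B3 map onto an alkyne bound as an ester to the ring A carboxyl. One cycloaddition across B1–B2 and B3–B4 can then close rings B and C together.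

## Logic of the disconnections

24 from 23. The lactol O–H is traced back to an O–CH(CH3)Ph ether, so the bond at stake is the exocyclic O–C(benzylic) bond and not a bond to the stereocentre. As a mixed acetal the centre cannot open, so 23 is configurationally fixed and can be purified as one diastereomer. The forward cleavage must be neutral and must spare the aldehyde and both C–O bonds at the acetal carbon, which points to hydrogenolysis.

23 from 21 and 22. The exocyclic C–O bond at the lactol carbon is cut. A hemiacetal that equilibrates through its open form cannot be made enantioselectively with confidence, so an enantiopure alcohol turns the racemate into separable diastereomers. The gain is that 21 may be racemic and all earlier chemistry achiral. The demand is an acid mild enough not to ionise 22, and a workable separation, with the unwanted epimer returned through 21.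

21 from 18. The lactone acyl–O bond of ring D is opened, B3–H becomes B3–Si, and the two aldehydes become acetals. All of these masks yield to aqueous acid in one operation. The B5 methyl ester needs no hydroxide, which ring C would not survive, because the hydrate of the neighbouring B6 aldehyde attacks it intramolecularly. The demand is ipso-protonation at B3 of a deactivated ring.

18 from 16 through 17. B1–B2 and B3–B4 are cut and the B4 hydroxyl is returned to an oxygen bridge on B1. Rings B and C both disappear, and the crowded ether junction moves from a fully substituted benzene to C2 of a furan, where it can be made by substitution. All ring B substituents already sit on the furan or the alkyne. The demand is a thermal cycloaddition over a seven-membered ester tether with a weak dienophile, and bridge opening at B1. The methyl ester is kept in 16 because a tert-butyl ester would not survive the heat, and the small trimethylsilyl group is kept because a larger one would slow both the cycloaddition and its later removal.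

16 from 13 and 15; 15 from 14. The ester O–C(sp) bond is cut. An ynol cannot be acylated, so the alkyne must be the electrophile and the carboxylate the nucleophile; the bond forms at oxygen, so hindrance of the carboxyl does not matter. 15 must come from the doubly silylated 14, because trivalent iodine displaces a silyl group and a monosilylated alkyne would lose its only one. The product is sensitive and must be used at once.

13 from 12 from 11. The O–allyl bond and the acetal C–O bonds are cut. The ring A carboxyl is di-ortho-substituted and shares the molecule with an unhindered methyl ester on the furan, so it needs an ester that is cleaved away from the acyl carbon. The acetals protect both aldehydes and turn the furan into an electron-rich diene. The demand is acetalisation without acid solvolysis of the furyl ether.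

11 from 10 and 5. The furan C2–O bond is cut. The bromine of 5 is β to a formyl group, so addition–elimination is available, and two fragments of similar size are joined. The demand is sufficient nucleophilicity of the chelated, hindered phenoxide of 10.

10 from 8, 7 and 6. The a3–CHO bond, the a4 O–CH3 bond and the ester O–allyl bond are cut. Only one position is ortho to the free phenol of 8, the two hydroxyls of 7 differ by hydrogen bonding, and 6 is alkylated at the carboxylate only.

5 from 4, 3, 2 and 1. The C–Br bond is cut, the oxidation level adjusted, and the symmetric diester desymmetrised. Bromine must enter next to the carbon that becomes the formyl group. Electrophilic substitution does that only while this carbon is a CH2OH group; with the formyl group in place the other α-position would react. Hence 3 is brominated and 4 is oxidised afterwards.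

## Other disconnections considered

Alternative 1: The cut is the B5–C(=O) bond and the lactone acyl–O bond of ring D, with rings A, B and C complete. In the forward step a zerovalent palladium catalyst with a wide-bite-angle diphosphine would insert into the B5–Br bond of bromo aldehyde A2. Carbonylation would follow, and the acyl palladium would be captured by the hemiacetal of the B6 aldehyde with alcohol 22, giving acetal A1. In its favour, carbonylative lactonisation of ortho-halo aryl carbonyl compounds is an established reaction type, so on mechanistic precedent it is better than the chosen plan. A single final hydrogenolysis would remove the benzyl and the 1-phenylethyl group together. Against it, oxidative addition at a bromide flanked by a benzyloxy and a formyl group is slow. Base and alcohol at elevated temperature threaten the ring C ester, and direct alkoxycarbonylation by the free alcohol competes. On stereochemistry it is the equal of the chosen plan: both give two acetal epimers and rely on separation. On structure it is weaker: it closes only ring D and leaves the construction of A2 with its crowded ether junction open. That would need a conventional ether coupling and lactonisation and would probably be longer.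

Alternative 2: The cut is B2–B3 and B5–B6, so ring B is built from acyclic pieces on the ether oxygen of ring A. The dianion of ketoester A5 would be acylated at its terminal carbon by the methyl ester of enoate A4. A magnesium alkoxide would then close the central carbon onto the methoxy-bearing carbon with loss of methanol, giving diaryl ether A3. In its favour, this is a well-precedented Claisen and aromatising-cyclisation sequence, so on mechanistic security it is better than the chosen plan. It also avoids any coupling of two complete arenes and sets B2–OH, B4–OH, the B5 ester and the B6 acetal in one operation. Against it, A4 is a tetrasubstituted, trioxygenated alkene that must first be built on the hindered phenol. The dianion may add in conjugate fashion at the methoxy-bearing carbon. Ring C still has to be closed in separate steps, and release of the tert-butyl ester by acid would also strip both acetals. It forms one ring where the chosen key step forms two, so step economy is somewhat worse. On stereochemistry it is equal, since the same resolution is needed.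

Alternative 3: The cut is the lactol C–O(H) bond, traced back to a C–B bond, together with the lactone acyl–O bond. A monovalent copper alkoxide catalyst with a bulky enantiopure diphosphine would add the boryl group of diboron reagent A8 to the B6 aldehyde of A7. The alkoxide would close onto the B5 methyl ester to give boryl phthalide A6, and stereoretentive oxidation would give the lactol. In its favour, it is the only plan that sets the stereocentre by catalyst control. On this point it is better than the chosen plan, which loses half the material per pass. Against it, a di-ortho-substituted aryl aldehyde is an untested substrate for this borylation, and the alkoxide base endangers the ring C ester. The C–B oxidation is normally run in basic peroxide, where the product lactol opens and racemises. The methoxymethyl ether and the ring A acetal would then still need acid. The chosen plan ends with a neutral step and is safer there. Like alternative 1, it builds no part of rings B and C, so its overall length depends on an unsolved route to A7.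

Key step: step 13

## Route

Step 1
Reactants: 1 dimethyl furan-3,4-dicarboxylate
Product: 2 4-(methoxycarbonyl)furan-3-carboxylic acid
Conditions: KOH (1.0 equiv), MeOH, 0 °C → rt; then aq. HCl, pH 2
Reagents that add atoms: potassium hydroxide, [K+].[OH-]
Why: Monosaponification of a symmetric diester by acyl–oxygen cleavage; the first carboxylate formed deactivates the neighbouring ester, and the two esters are equivalent, so no regiochemical question arises.

Step 2
Reactants: 2 4-(methoxycarbonyl)furan-3-carboxylic acid
Product: 3 methyl 4-(hydroxymethyl)furan-3-carboxylate
Conditions: BH3·THF (1.5 equiv), THF, 0 °C → rt; MeOH quench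
Reagents that add atoms: none
Why: Chemoselective borane reduction: the acid is reduced through its acyloxyborane much faster than the conjugated methyl ester, and the furan is inert.

Step 3
Reactants: 3 methyl 4-(hydroxymethyl)furan-3-carboxylate
Product: 4 methyl 5-bromo-4-(hydroxymethyl)furan-3-carboxylate
Conditions: NBS (1.05 equiv), DMF, 0 °C, dark
Reagents that add atoms: N-bromosuccinimide, O=C1CCC(=O)N1Br
Why: Electrophilic bromination at a furan α-position; attack at C5 puts the positive charge on C4 (alkyl-type CH2OH substituent) whereas attack at C2 would put it on the ester-bearing C3, so C5 should be favoured. The bromination is placed before the oxidation because a formyl group on C4 would reverse this preference.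

Step 4
Reactants: 4 methyl 5-bromo-4-(hydroxymethyl)furan-3-carboxylate
Product: 5 methyl 5-bromo-4-formylfuran-3-carboxylate
Conditions: Dess–Martin periodinane (1.2 equiv), CH2Cl2, 0 °C → rt
Reagents that add atoms: none
Why: Dess–Martin oxidation of a primary heteroaryl carbinol stops at the aldehyde and tolerates the bromofuran and the ester.

Step 5
Reactants: 6 orsellinic acid (2,4-dihydroxy-6-methylbenzoic acid)
Product: 7 allyl 2,4-dihydroxy-6-methylbenzoate
Conditions: allyl bromide (1.1 equiv), KHCO3 (1.2 equiv), DMF, rt
Reagents that add atoms: allyl bromide, C=CCBr
Why: Hydrogencarbonate deprotonates only the carboxylic acid, and the carboxylate is alkylated at oxygen by SN2, which is insensitive to the ortho substituents; the phenols stay free.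

Step 6
Reactants: 7 allyl 2,4-dihydroxy-6-methylbenzoate
Product: 8 allyl 2-hydroxy-4-methoxy-6-methylbenzoate
Conditions: MeI (1.1 equiv), K2CO3 (1.1 equiv), acetone, rt → 40 °C
Reagents that add atoms: iodomethane, CI
Why: Williamson etherification; the a2 hydroxyl is chelated to the ester carbonyl and is the less acidic and less nucleophilic one, so the a4 hydroxyl should be methylated selectively.

Step 7
Reactants: 8 allyl 2-hydroxy-4-methoxy-6-methylbenzoate
Product: 10 allyl 3-formyl-2-hydroxy-4-methoxy-6-methylbenzoate, via salicyl alcohol 9 (not isolated)
Conditions: MgCl2 (2 equiv), Et3N (4 equiv), (CH2O)n (6 equiv), MeCN, reflux; aq. HCl work-up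
Reagents that add atoms: paraformaldehyde (as formaldehyde), C=O
Why: Magnesium-mediated ortho-formylation of a phenol: the magnesium phenoxide delivers formaldehyde through a chelate to the only free ortho carbon (a3, also activated by the methoxy and methyl groups), and the benzylic alkoxide of 9 is oxidised by a second formaldehyde through hydride transfer (Oppenauer type).

Step 8
Reactants: 10 allyl 3-formyl-2-hydroxy-4-methoxy-6-methylbenzoate; 5 methyl 5-bromo-4-formylfuran-3-carboxylate
Product: 11 allyl 3-formyl-2-{[3-formyl-4-(methoxycarbonyl)furan-2-yl]oxy}-4-methoxy-6-methylbenzoate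
Conditions: Cs2CO3 (1.3 equiv), DMF, 60 °C
Reagents that add atoms: none
Why: Nucleophilic aromatic substitution by addition–elimination: the bromine of 5 sits on a furan α-carbon β to the formyl group (a β-bromo enal), so the cesium phenoxide of 10 adds there, the formyl group takes up the charge, and bromide leaves.

Step 9
Reactants: 11 allyl 3-formyl-2-{[3-formyl-4-(methoxycarbonyl)furan-2-yl]oxy}-4-methoxy-6-methylbenzoate
Product: 12 allyl 3-(dimethoxymethyl)-2-{[3-(dimethoxymethyl)-4-(methoxycarbonyl)furan-2-yl]oxy}-4-methoxy-6-methylbenzoate
Conditions: HC(OMe)3 (6 equiv), MeOH, PPTS (0.1 equiv), 40 °C; Et3N quench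
Reagents that add atoms: trimethyl orthoformate, COC(OC)OC; methanol, CO
Why: Acid-catalysed acetalisation driven by the orthoformate as water scavenger; the weak acid and the furan ester, which disfavours ring protonation, should prevent solvolysis of the furyl ether. The acetals protect both aldehydes and turn the push–pull furan into an electron-rich diene.

Step 10
Reactants: 12 allyl 3-(dimethoxymethyl)-2-{[3-(dimethoxymethyl)-4-(methoxycarbonyl)furan-2-yl]oxy}-4-methoxy-6-methylbenzoate
Product: 13 potassium 3-(dimethoxymethyl)-2-{[3-(dimethoxymethyl)-4-(methoxycarbonyl)furan-2-yl]oxy}-4-methoxy-6-methylbenzoate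
Conditions: Pd(PPh3)4 (3 mol%), potassium 2-ethylhexanoate (1.05 equiv), CH2Cl2/EtOAc, rt; salt precipitated with Et2O and washed free of phosphine
Reagents that add atoms: potassium 2-ethylhexanoate, CCCCC(CC)C(=O)[O-].[K+]
Why: Tsuji–Trost allyl transfer: zerovalent palladium ionises the allyl ester and passes the allyl group to 2-ethylhexanoate, which frees the di-ortho-substituted carboxyl under neutral conditions. No saponification could do this without cleaving the furan methyl ester first; the acetals are untouched.

Step 11
Reactants: 14 bis(trimethylsilyl)acetylene
Product: 15 phenyl[(trimethylsilyl)ethynyl]iodonium trifluoromethanesulfonate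
Conditions: PhI(OAc)2 (1.0 equiv), Tf2O (0.5 equiv), CH2Cl2, 0 °C; then 14 (1.0 equiv), 0 °C → rt
Reagents that add atoms: (diacetoxyiodo)benzene, CC(=O)OI(OC(C)=O)c1ccccc1; trifluoromethanesulfonic anhydride, O=S(=O)(OS(=O)(=O)C(F)(F)F)C(F)(F)F
Why: Tf2O turns the diacetate into a μ-oxo-bridged trivalent iodine triflate, which replaces one silyl group of the alkyne by electrophilic ipso-substitution (silicon–iodine exchange). The second silyl group stays because the iodonium group deactivates the alkyne, which is why the doubly silylated alkyne is needed.

Step 12
Reactants: 13 potassium 3-(dimethoxymethyl)-2-{[3-(dimethoxymethyl)-4-(methoxycarbonyl)furan-2-yl]oxy}-4-methoxy-6-methylbenzoate; 15 phenyl[(trimethylsilyl)ethynyl]iodonium trifluoromethanesulfonate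
Product: 16 (trimethylsilyl)ethynyl 3-(dimethoxymethyl)-2-{[3-(dimethoxymethyl)-4-(methoxycarbonyl)furan-2-yl]oxy}-4-methoxy-6-methylbenzoate
Conditions: 18-crown-6 (0.1 equiv), CH2Cl2, −40 °C → 0 °C; filtration through neutral Al2O3; used at once
Reagents that add atoms: none
Why: Alkynylation of a carboxylate by an alkynyl(aryl)iodonium salt: the carboxylate adds to the β-carbon, iodobenzene leaves to give an alkylidene carbene, and a 1,2-silyl shift gives the alkynyl ester. The bond forms at oxygen, so the hindered carboxyl is no obstacle, and the same hindrance shields the acyl carbon of the product.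

Step 13
Reactants: 16 (trimethylsilyl)ethynyl 3-(dimethoxymethyl)-2-{[3-(dimethoxymethyl)-4-(methoxycarbonyl)furan-2-yl]oxy}-4-methoxy-6-methylbenzoate
Product: 18 methyl 4,6-bis(dimethoxymethyl)-8-hydroxy-3-methoxy-1-methyl-11-oxo-9-(trimethylsilyl)-11H-dibenzo[b,e][1,4]dioxepine-7-carboxylate, via oxa-bridged cycloadduct 17 (not isolated)
Conditions: 1,2-Cl2C6H4 (0.005 M, degassed), 2,6-di-tert-butyl-4-methylpyridine (0.2 equiv), 170 °C, sealed vessel
Reagents that add atoms: none
Why: Proposed new method: the closest known reaction type is the thermal intramolecular Diels–Alder reaction of furans with tethered alkynes, whose 7-oxanorbornadiene adducts open to phenols; a seven-membered tether ring and an alkynyl ester as dienophile have no precedent. Heating should bring the alkyne across furan C2 and C5 in a concerted, asynchronous [4+2] cycloaddition that forms B1–B2 and B3–B4 and gives 17. Ring B is closed by the cycloaddition itself, and ring C is closed in the same event as the tether ring through the new B1–B2 bond. The ortho-disubstituted ring A holds the five tether atoms close to the furan, although the ester must first turn into its less favoured, lactone-like conformation. In 17 the bridgehead B1 is a ketal carbon, so the bridge C–O bond should ionise there to an aryloxy-stabilised cation; loss of the B4 proton then gives the phenol, which makes the sequence irreversible and removes both bridgehead stereocentres, so none has to be controlled. Regiochemistry is fixed by the tether, and the direction of bridge opening (B1–O and not B4–O) is secured by the aryloxy donor on B1, so the oxygen stays on B4. The acetal on furan C3 keeps the diene electron-rich and offsets the weak activation of the dienophile, whose polarisation opposes the orientation forced by the tether; hence the high temperature. High dilution and the hindered pyridine are meant to suppress intermolecular acyl transfer from the alkynyl ester and acid-induced loss of the acetals.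

Step 14
Reactants: 18 methyl 4,6-bis(dimethoxymethyl)-8-hydroxy-3-methoxy-1-methyl-11-oxo-9-(trimethylsilyl)-11H-dibenzo[b,e][1,4]dioxepine-7-carboxylate
Product: 21 (±)-1,4-dihydroxy-10-methoxy-8-methyl-3,7-dioxo-1,3-dihydro-7H-isobenzofuro[4,5-b][1,4]benzodioxepine-11-carbaldehyde (racemic lactol), via silylated dialdehyde ester 19 (not isolated), via silylated lactol 20 (not isolated)
Conditions: TFA/H2O (9:1), 0 °C → 45 °C
Reagents that add atoms: water, O
Why: Aqueous acid first hydrolyses both acetals (19); the hydrate of the B6 aldehyde then attacks the neighbouring B5 methyl ester and expels methanol, closing ring D without hydroxide and so sparing ring C (20). The B3 silyl group is finally lost by ipso-protonation (protodesilylation), helped by the ortho phenol and by relief of strain.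

Step 15
Reactants: 21 (±)-1,4-dihydroxy-10-methoxy-8-methyl-3,7-dioxo-1,3-dihydro-7H-isobenzofuro[4,5-b][1,4]benzodioxepine-11-carbaldehyde; 22 (R)-1-phenylethanol
Product: 23 (1S)-4-hydroxy-10-methoxy-8-methyl-3,7-dioxo-1-[(1R)-1-phenylethoxy]-1,3-dihydro-7H-isobenzofuro[4,5-b][1,4]benzodioxepine-11-carbaldehyde
Conditions: 22 (3 equiv), PPTS (0.1 equiv), ClCH2CH2Cl, 4 Å MS, 50 °C; chromatographic separation from the acetal epimer
Reagents that add atoms: none
Why: Acid-catalysed exchange of the lactol hydroxyl for an alkoxy group (pseudo-ester formation of a 3-hydroxyphthalide) gives two diastereomeric acetals because the alcohol is one enantiomer. The stereocentre of the target is set here by isolating the (S)-acetal, to be assigned by crystallography; the weak acid avoids ionisation of the benzylic alcohol, and the other epimer can be returned to 21 under the conditions of step 14.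

Step 16
Reactants: 23 (1S)-4-hydroxy-10-methoxy-8-methyl-3,7-dioxo-1-[(1R)-1-phenylethoxy]-1,3-dihydro-7H-isobenzofuro[4,5-b][1,4]benzodioxepine-11-carbaldehyde
Product: 24 (1S)-1,4-dihydroxy-10-methoxy-8-methyl-3,7-dioxo-1,3-dihydro-7H-isobenzofuro[4,5-b][1,4]benzodioxepine-11-carbaldehyde (target, CNP0216483.1)
Conditions: H2 (1 atm), Pd/C (10 wt%), EtOAc, rt; stopped at full conversion, filtered and evaporated cold
Reagents that add atoms: none
Why: Hydrogenolysis cleaves the benzylic O–C bond of the 1-phenylethyl group and not a bond to the acetal carbon, so the lactol should be released with retention under neutral aprotic conditions, as in the debenzylation of benzyl glycosides. The ring A aldehyde is shielded by two ortho substituents and deactivated by the ortho methoxy group.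

## Compound list

1 | dimethyl furan-3,4-dicarboxylate | COC(=O)c1cocc1C(=O)OC | starting material
2 | 4-(methoxycarbonyl)furan-3-carboxylic acid | COC(=O)c1cocc1C(=O)O | intermediate
3 | methyl 4-(hydroxymethyl)furan-3-carboxylate | COC(=O)c1cocc1CO | intermediate
4 | methyl 5-bromo-4-(hydroxymethyl)furan-3-carboxylate | COC(=O)c1coc(Br)c1CO | intermediate
5 | methyl 5-bromo-4-formylfuran-3-carboxylate | COC(=O)c1coc(Br)c1C=O | intermediate
6 | orsellinic acid (2,4-dihydroxy-6-methylbenzoic acid) | Cc1cc(O)cc(O)c1C(=O)O | starting material
7 | allyl 2,4-dihydroxy-6-methylbenzoate | C=CCOC(=O)c1c(C)cc(O)cc1O | intermediate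
8 | allyl 2-hydroxy-4-methoxy-6-methylbenzoate | C=CCOC(=O)c1c(C)cc(OC)cc1O | intermediate
9 | allyl 2-hydroxy-3-(hydroxymethyl)-4-methoxy-6-methylbenzoate (salicyl alcohol, not isolated) | C=CCOC(=O)c1c(C)cc(OC)c(CO)c1O | intermediate
10 | allyl 3-formyl-2-hydroxy-4-methoxy-6-methylbenzoate | C=CCOC(=O)c1c(C)cc(OC)c(C=O)c1O | intermediate
11 | allyl 3-formyl-2-{[3-formyl-4-(methoxycarbonyl)furan-2-yl]oxy}-4-methoxy-6-methylbenzoate | C=CCOC(=O)c1c(C)cc(OC)c(C=O)c1Oc1occ(C(=O)OC)c1C=O | intermediate
12 | allyl 3-(dimethoxymethyl)-2-{[3-(dimethoxymethyl)-4-(methoxycarbonyl)furan-2-yl]oxy}-4-methoxy-6-methylbenzoate | C=CCOC(=O)c1c(C)cc(OC)c(C(OC)OC)c1Oc1occ(C(=O)OC)c1C(OC)OC | intermediate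
13 | potassium 3-(dimethoxymethyl)-2-{[3-(dimethoxymethyl)-4-(methoxycarbonyl)furan-2-yl]oxy}-4-methoxy-6-methylbenzoate | [K+].[O-]C(=O)c1c(C)cc(OC)c(C(OC)OC)c1Oc1occ(C(=O)OC)c1C(OC)OC | intermediate
14 | bis(trimethylsilyl)acetylene | C[Si](C)(C)C#C[Si](C)(C)C | starting material
15 | phenyl[(trimethylsilyl)ethynyl]iodonium trifluoromethanesulfonate | C[Si](C)(C)C#C[I+]c1ccccc1.[O-]S(=O)(=O)C(F)(F)F | intermediate
16 | (trimethylsilyl)ethynyl 3-(dimethoxymethyl)-2-{[3-(dimethoxymethyl)-4-(methoxycarbonyl)furan-2-yl]oxy}-4-methoxy-6-methylbenzoate (key-step precursor) | COc1cc(C)c(C(=O)OC#C[Si](C)(C)C)c(Oc2occ(C(=O)OC)c2C(OC)OC)c1C(OC)OC | intermediate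
17 | oxa-bridged cycloadduct (7-oxanorbornadiene; the former furan oxygen bridges B1 and B4; B2=B3 and B5=B6 double bonds; racemic; not isolated) | COc1cc(C)c2c(c1C(OC)OC)OC13OC(C(C(=O)OC)=C1C(OC)OC)C([Si](C)(C)C)=C3OC2=O | intermediate
18 | methyl 4,6-bis(dimethoxymethyl)-8-hydroxy-3-methoxy-1-methyl-11-oxo-9-(trimethylsilyl)-11H-dibenzo[b,e][1,4]dioxepine-7-carboxylate (key-step product) | COc1cc(C)c2c(c1C(OC)OC)Oc1c(c([Si](C)(C)C)c(O)c(C(=O)OC)c1C(OC)OC)OC2=O | intermediate
19 | methyl 4,6-diformyl-8-hydroxy-3-methoxy-1-methyl-11-oxo-9-(trimethylsilyl)-11H-dibenzo[b,e][1,4]dioxepine-7-carboxylate (not isolated) | COc1cc(C)c2c(c1C=O)Oc1c(c([Si](C)(C)C)c(O)c(C(=O)OC)c1C=O)OC2=O | intermediate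
20 | (±)-1,4-dihydroxy-10-methoxy-8-methyl-3,7-dioxo-5-(trimethylsilyl)-1,3-dihydro-7H-isobenzofuro[4,5-b][1,4]benzodioxepine-11-carbaldehyde (not isolated) | COc1cc(C)c2c(c1C=O)Oc1c(c([Si](C)(C)C)c(O)c3c1C(O)OC3=O)OC2=O | intermediate
21 | (±)-1,4-dihydroxy-10-methoxy-8-methyl-3,7-dioxo-1,3-dihydro-7H-isobenzofuro[4,5-b][1,4]benzodioxepine-11-carbaldehyde (racemic lactol) | COc1cc(C)c2c(c1C=O)Oc1c(cc(O)c3c1C(O)OC3=O)OC2=O | intermediate
22 | (R)-1-phenylethanol | C[C@@H](O)c1ccccc1 | starting material
23 | (1S)-4-hydroxy-10-methoxy-8-methyl-3,7-dioxo-1-[(1R)-1-phenylethoxy]-1,3-dihydro-7H-isobenzofuro[4,5-b][1,4]benzodioxepine-11-carbaldehyde | COc1cc(C)c2c(c1C=O)Oc1c(cc(O)c3c1[C@@H](O[C@H](C)c1ccccc1)OC3=O)OC2=O | intermediate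
24 | (1S)-1,4-dihydroxy-10-methoxy-8-methyl-3,7-dioxo-1,3-dihydro-7H-isobenzofuro[4,5-b][1,4]benzodioxepine-11-carbaldehyde | COc1cc(C)c2c(c1C=O)Oc1c(cc(O)c3c1[C@@H](O)OC3=O)OC2=O | target

## Step count and least certain steps

Total: 16 steps. Longest linear sequence: 12 steps (steps 1–4, 8–10, 12–16).

**Step 13 (key step, proposed new method).** The most likely failure is thermal breakdown of the alkynyl ester (acyl migration, or solvolysis by traces of water) before any cycloaddition occurs. The ester must adopt its unfavoured conformation and the dienophile is only weakly activated; loss of the acetals at 170 °C is the second risk. The fallback uses known chemistry, sets out from 12 and returns at 21. An intermolecular Diels–Alder reaction of 12 with 3-butyn-2-one (toluene, 80–110 °C) is a known reaction type for 2-oxygenated furans and acyl alkynes. The electron-rich C5 should bond to the alkyne β-carbon and the bridge should open in the same way, giving the B2-acetyl B4-phenol diaryl ether F1. Baeyer–Villiger oxidation (mCPBA, Na2HPO4, CH2Cl2) with aryl migration should give the B2 acetate F2. Pd(PPh3)4 with excess morpholine in THF should remove the allyl group and cleave the aryl acetate in one operation, giving the hydroxy acid F3. Carbodiimide lactonisation at high dilution (EDC·HCl, DMAP, CH2Cl2), the established way to close ring C of depsidones, should give the silicon-free depsidone bis-acetal F4, which under the conditions of step 14 gives 21.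

**Step 12.** The silyl alkynyl ester may decompose during formation or handling, through protonation at the alkyne β-carbon, attack at the acyl carbon or desilylation, since it is an active ester. The alkylidene carbene may also be diverted. The fallback sets out from 13 and returns at 16, with the polarity of the partners reversed. Two equivalents of 13 and PhICl2 (CH2Cl2, 0 °C) give the bis(aroyloxy)iodobenzene F5. Lithium (trimethylsilyl)acetylide, from trimethylsilylacetylene and n-BuLi in THF at −78 °C, displaces one carboxylate at iodine. The alkynyl(phenyl)iodonium carboxylate so formed should collapse within the ion pair to 16, with one equivalent of the carboxylate recovered.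

**Step 8.** Substitution may be slow, with base-induced decomposition of 5 competing, because the phenoxide of 10 is hindered and delocalised into two ortho carbonyl groups. The fallback sets out from 5 and 10 and returns at 12. 5 is first acetalised (HC(OMe)3, MeOH, PPTS) to the bromofuran acetal F6. A copper-catalysed Ullmann-type etherification of 10 with F6 (CuI, picolinic acid, K3PO4, DMSO, 90 °C) forms the ether at the metal and does not depend on addition–elimination. The resulting mono-acetal diaryl ether F7 is acetalised at the ring A aldehyde under the conditions of step 9 to give 12.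

**Step 14.** Protodesilylation may stall, because ring B is deactivated by the lactone and the ester oxygen, under conditions still mild enough for ring C. The fallback sets out from 18 and returns at 21. Dilute acid (1 M HCl, THF, rt) is used only for acetal hydrolysis and lactol closure, and 20 is isolated. Ipso-iododesilylation with ICl (CH2Cl2, 0 °C), which needs no ring protonation, gives the B3 iodide F8. Radical deiodination ((Me3Si)3SiH, AIBN, toluene, 80 °C) then gives 21.

**Step 16.** Over-reduction of the ring A aldehyde, or hydrogenolysis at the acetal carbon (which is benzylic to ring B), may compete with cleavage of the auxiliary. The fallback sets out from 21 and returns at 24 by an oxidative release. 21 is acetalised under the conditions of step 15 with (R)-1-(4-methoxyphenyl)ethanol, and the (S)-acetal F9 is separated. DDQ in CH2Cl2 with pH 7 buffer should remove the electron-rich benzylic group as a ketone, without reductant, acid or base, to give 24.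

## Further compounds

F1 | step 13 | allyl 2-[2-acetyl-6-(dimethoxymethyl)-4-hydroxy-5-(methoxycarbonyl)phenoxy]-3-(dimethoxymethyl)-4-methoxy-6-methylbenzoate | C=CCOC(=O)c1c(C)cc(OC)c(C(OC)OC)c1Oc1c(C(C)=O)cc(O)c(C(=O)OC)c1C(OC)OC
F2 | step 13 | allyl 2-[2-acetoxy-6-(dimethoxymethyl)-4-hydroxy-5-(methoxycarbonyl)phenoxy]-3-(dimethoxymethyl)-4-methoxy-6-methylbenzoate | C=CCOC(=O)c1c(C)cc(OC)c(C(OC)OC)c1Oc1c(OC(C)=O)cc(O)c(C(=O)OC)c1C(OC)OC
F3 | step 13 | 2-[6-(dimethoxymethyl)-2,4-dihydroxy-5-(methoxycarbonyl)phenoxy]-3-(dimethoxymethyl)-4-methoxy-6-methylbenzoic acid | OC(=O)c1c(C)cc(OC)c(C(OC)OC)c1Oc1c(O)cc(O)c(C(=O)OC)c1C(OC)OC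
F4 | step 13 | methyl 4,6-bis(dimethoxymethyl)-8-hydroxy-3-methoxy-1-methyl-11-oxo-11H-dibenzo[b,e][1,4]dioxepine-7-carboxylate | COc1cc(C)c2c(c1C(OC)OC)Oc1c(cc(O)c(C(=O)OC)c1C(OC)OC)OC2=O
F5 | step 12 | bis(aroyloxy)iodobenzene carrying two acyl groups of 13 | O=C(OI(OC(=O)c1c(C)cc(OC)c(C(OC)OC)c1Oc1occ(C(=O)OC)c1C(OC)OC)c1ccccc1)c1c(C)cc(OC)c(C(OC)OC)c1Oc1occ(C(=O)OC)c1C(OC)OC
F6 | step 8 | methyl 5-bromo-4-(dimethoxymethyl)furan-3-carboxylate | COC(=O)c1coc(Br)c1C(OC)OC
F7 | step 8 | allyl 2-{[3-(dimethoxymethyl)-4-(methoxycarbonyl)furan-2-yl]oxy}-3-formyl-4-methoxy-6-methylbenzoate | C=CCOC(=O)c1c(C)cc(OC)c(C=O)c1Oc1occ(C(=O)OC)c1C(OC)OC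
F8 | step 14 | (±)-1,4-dihydroxy-5-iodo-10-methoxy-8-methyl-3,7-dioxo-1,3-dihydro-7H-isobenzofuro[4,5-b][1,4]benzodioxepine-11-carbaldehyde | COc1cc(C)c2c(c1C=O)Oc1c(c(I)c(O)c3c1C(O)OC3=O)OC2=O
F9 | step 16 | (1S)-4-hydroxy-10-methoxy-1-[(1R)-1-(4-methoxyphenyl)ethoxy]-8-methyl-3,7-dioxo-1,3-dihydro-7H-isobenzofuro[4,5-b][1,4]benzodioxepine-11-carbaldehyde | COc1cc(C)c2c(c1C=O)Oc1c(cc(O)c3c1[C@@H](O[C@H](C)c1ccc(OC)cc1)OC3=O)OC2=O
A1 | alternative 1 | benzyl-protected depsidone (R)-1-phenylethyl acetal with (S)-acetal carbon | COc1cc(C)c2c(c1C=O)Oc1c(cc(OCc3ccccc3)c3c1[C@@H](O[C@H](C)c1ccccc1)OC3=O)OC2=O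
A2 | alternative 1 | depsidone with B4 benzyl ether, B5 bromide and B6 aldehyde | COc1cc(C)c2c(c1C=O)Oc1c(cc(OCc3ccccc3)c(Br)c1C=O)OC2=O
A3 | alternative 2 | diaryl ether with complete ring B (B2 and B4 phenols, B5 methyl ester, B6 acetal, ring A tert-butyl ester) | COC(=O)c1c(O)cc(O)c(Oc2c(C(OC)OC)c(OC)cc(C)c2C(=O)OC(C)(C)C)c1C(OC)OC
A4 | alternative 2 | methyl 2-aryloxy-3,4,4-trimethoxybut-2-enoate on the ring A phenol (ring A tert-butyl ester and acetal) | COC(=O)C(Oc1c(C(OC)OC)c(OC)cc(C)c1C(=O)OC(C)(C)C)=C(OC)C(OC)OC
A5 | alternative 2 | methyl acetoacetate | COC(=O)CC(C)=O
A6 | alternative 3 | (R)-3-boryl phthalide depsidone (B4 methoxymethyl ether, ring A acetal) | COc1cc(C)c2c(c1C(OC)OC)Oc1c(cc(OCOC)c3c1[C@@H](B1OC(C)(C)C(C)(C)O1)OC3=O)OC2=O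
A7 | alternative 3 | depsidone with B4 methoxymethyl ether, B5 methyl ester, B6 aldehyde and ring A acetal | COc1cc(C)c2c(c1C(OC)OC)Oc1c(cc(OCOC)c(C(=O)OC)c1C=O)OC2=O
A8 | alternative 3 | bis(pinacolato)diboron | CC1(C)OB(OC1(C)C)B1OC(C)(C)C(C)(C)O1
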